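The route rests on cutting the O1–C8a bond of ring C in the top catechin unit. There O1 is flanked by the ring A carbon C8a and by C2. This is the pattern left when the aryl carbon of an indan-1-one migrates to a peracid oxygen. The precursor is a (3S)-4,6-dibenzyloxyindan-1-one with a bare C2 methylene. Its C3 (the future flavan C4) is bonded to C8 of a perbenzylated catechin trimer assembled by cationic 4→8 couplings. One peracid operation moves C7a from carbon to oxygen and enlarges the cyclopentanone to the six-membered lactone, leaving C4 untouched. Aryllithium addition, cyclodehydration and anti hydroboration then relay C4 to C2 and C3.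

Key step: step 11

Assumption: the bisphosphine in step 10 is chosen to be the antipode that gives 3S. The sense is checked on the chalcone made from monomeric penta-O-benzylcatechin-8-carbaldehyde.
Assumption: 4 and 6 are drawn as the 4β-ethers (3,4-cis). Either C4 epimer ionises to the same cation, so this centre has no bearing on the route.

Step 1
Reactants: 1 (+)-catechin
Product: 2 5,7,3',4'-tetra-O-benzyl-(+)-catechin (2R,3S; 3-OH free)
Conditions: BnBr (4.4 equiv), K2CO3, DMF, argon, 0 °C to rt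
Reagents that add atoms: benzyl bromide, BrCc1ccccc1
Why: Williamson etherification with a carbonate base alkylates only the four acidic phenols while the secondary 3-OH stays free, and working under argon at or below room temperature avoids the base-induced ring opening that would epimerise C2.

Step 2
Reactants: 2 5,7,3',4'-tetra-O-benzyl-(+)-catechin
Product: 3 3,5,7,3',4'-penta-O-benzyl-(+)-catechin (2R,3S)
Conditions: NaH, BnBr, DMF, 0 °C to rt
Reagents that add atoms: benzyl bromide, BrCc1ccccc1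
Why: Williamson etherification of the sodium alkoxide caps the last hydroxyl, and with every phenol already blocked no quinone methide can form, so 2R and 3S are retained.

Step 3
Reactants: 3 penta-O-benzyl-(+)-catechin
Product: 4 (2R,3S,4S)-penta-O-benzyl-4-(2-ethoxyethoxy)catechin
Conditions: DDQ (2 equiv), HOCH2CH2OEt, CH2Cl2, 0 °C to rt
Reagents that add atoms: 2-ethoxyethanol, CCOCCO
Why: Benzylic C–H oxidation by hydride abstraction: DDQ takes the hydride from C4, the only benzylic position conjugated with the three oxygen donors of ring A, and the alcohol traps the cation mainly from the face anti to the C2 aryl group, a configuration that is erased again on ionisation.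

Step 4
Reactants: 4 4-(2-ethoxyethoxy) electrophile; 3 penta-O-benzyl-(+)-catechin (4 equiv, excess recovered)
Product: 5 deca-O-benzyl catechin-(4α→8)-catechin (upper unit 2R,3S,4S; lower unit 2R,3S)
Conditions: Me3SiOTf (cat.), CH2Cl2, −78 °C
Reagents that add atoms: none
Why: Friedel–Crafts alkylation by a C4 benzylic cation, the standard interflavan bond formation: the silyl triflate ionises the C4 ether, C8 of 3 (more nucleophilic and less flanked than C6) attacks anti to the neighbouring 3-OBn group to set 4S (3,4-trans), and the excess of 3 outcompetes self-condensation of 4.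

Step 5
Reactants: 4 4-(2-ethoxyethoxy) electrophile
Product: 6 (2R,3S,4S)-8-bromo-penta-O-benzyl-4-(2-ethoxyethoxy)catechin
Conditions: NBS (1.0 equiv), CH2Cl2, −78 to 0 °C
Reagents that add atoms: N-bromosuccinimide, O=C1CCC(=O)N1Br
Why: Electrophilic aromatic bromination of the phloroglucinol-type ring A goes to C8, which is less shielded than C6 between two benzyloxy groups, and since only succinimide is released the acid-labile C4 ether survives.

Step 6
Reactants: 6 8-bromo electrophile; 5 deca-O-benzyl dimer (1.2 equiv)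
Product: 7 8-bromo-pentadeca-O-benzyl catechin-(4α→8)-catechin-(4α→8)-catechin
Conditions: Me3SiOTf (cat.), CH2Cl2, −78 to −40 °C
Reagents that add atoms: none
Why: The same Friedel–Crafts alkylation, now near equimolar because the C8 bromine stops 6 from acting as a nucleophile: the free C8 of the upper unit of 5 is the most reactive site and adds anti to the 3-OBn group of the cation, which sets the new 4R centre.

Step 7
Reactants: 7 8-bromo trimer
Product: 9 pentadeca-O-benzyl trimer 8-carbaldehyde, via lithiated trimer 8 (not isolated)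
Conditions: n-BuLi (1.2 equiv), THF, −78 °C; DMF, −78 °C to 0 °C; H2O
Reagents that add atoms: N,N-dimethylformamide, CN(C)C=O
Why: Bromine–lithium exchange followed by formylation with DMF (Bouveault aldehyde synthesis) turns the former capping group into the one-carbon handle exactly at C8, and benzyl aryl ethers tolerate n-BuLi for a short time at −78 °C.

Step 8
Reactants: 10 3',5'-dibenzyloxyacetophenone
Product: 11 2'-bromo-3',5'-dibenzyloxyacetophenone
Conditions: NBS (1.05 equiv), MeCN, 0 °C to rt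
Reagents that add atoms: N-bromosuccinimide, O=C1CCC(=O)N1Br
Why: Electrophilic aromatic bromination in a polar solvent attacks the ring position para to one benzyloxy group and ortho to the other (C2'), as is known for 3,5-dialkoxyaryl ketones, in preference to the crowded C4' and to the enolisable methyl group.

Step 9
Reactants: 9 trimer 8-carbaldehyde; 11 2'-bromo-3',5'-dibenzyloxyacetophenone (1.5 equiv)
Product: 12 (E)-1-(2-bromo-3,5-dibenzyloxyphenyl)-3-(pentadeca-O-benzyl trimer-8-yl)prop-2-en-1-one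
Conditions: KOH, THF–EtOH, rt to 40 °C
Reagents that add atoms: none
Why: Claisen–Schmidt condensation: the methyl ketone enolate adds to the non-enolisable aldehyde and E1cB loss of water gives the conjugated E-enone, as 2,4,6-trialkoxybenzaldehydes are known to do, while benzyl ethers, the aryl bromide and the capped flavan units are inert to hydroxide.

Step 10
Reactants: 12 2'-bromochalcone
Product: 13 (3S)-4,6-dibenzyloxy-3-(pentadeca-O-benzyl trimer-8-yl)indan-1-one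
Conditions: Pd(OAc)2 (10 mol %), 3,5-Xyl-MeO-BIPHEP (12 mol %, whichever enantiomer leads to 3S), HCO2Na (2 equiv), DMF–ethylene glycol, 80 °C
Reagents that add atoms: none
Why: Intramolecular asymmetric reductive Heck reaction, known for 2'-halochalcones: zerovalent palladium inserts into the C–Br bond, the glycol-assisted cationic aryl–palladium bisphosphine complex bonds the aryl carbon to Cβ (formal 5-endo closure), the palladium enolate is protonated and formate returns the metal to the zerovalent state, the chiral ligand choosing the Cβ face and so setting 3S, while any minor C3 epimer is a separable diastereomer because the trimer is homochiral.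

Step 11
Reactants: 13 (3S)-3-arylindan-1-one
Product: 15 (4S)-5,7-dibenzyloxy-4-(pentadeca-O-benzyl trimer-8-yl)-3,4-dihydrocoumarin, via peroxy hemiketal 14 (not isolated)
Conditions: m-CPBA (purified, 2.5 equiv), TsOH·H2O (10 mol %), CH2Cl2, 0–4 °C, dark
Reagents that add atoms: m-chloroperbenzoic acid, OOC(=O)c1cccc(Cl)c1
Why: Acid-assisted addition of the peracid to C1=O gives the tetrahedral Criegee adduct 14, in which the C1–C7a bond lying antiperiplanar to the O–O bond shifts to the proximal oxygen as m-chlorobenzoate leaves, forming O1–C8a. The closest known reaction type is the Baeyer–Villiger expansion of enantioenriched 3-arylindan-1-ones to 4-aryl-3,4-dihydrocoumarins under peracid with a catalytic sulfonic acid, which is chosen because a conjugated aryl ketone adds a purely buffered peracid too slowly. Ring C is not closed by a cyclisation but by one-atom enlargement of the existing five-membered ring through this 1,2-shift. No stereocentre is created, and C3 is neither part of the migrating bond nor enolisable, so 3S is carried over unchanged as 4S. Aryl rather than alkyl migration is secured by keeping C2 as an unsubstituted primary CH2, which is why the flavan C3 oxygen is introduced only afterwards, since an α-alkoxy carbon would outrun the aryl group. Attack at the ketone rather than at the arenes is favoured because both benzyloxy groups are meta to the acyl carbon and do not deactivate it, each lower ring A keeps only a C6–H walled in by two benzyloxy groups, the indanone arene is acyl-deactivated, and the perbenzylated interflavan bonds that persist under Me3SiOTf should tolerate cold catalytic acid.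

Step 12
Reactants: 15 (4S)-4-aryl-3,4-dihydrocoumarin; 16 4-bromo-1,2-bis(benzyloxy)benzene (1.3 equiv)
Product: 18 (3S)-1-(3,4-dibenzyloxyphenyl)-3-(2-hydroxy-4,6-dibenzyloxyphenyl)-3-(pentadeca-O-benzyl trimer-8-yl)propan-1-one, via 3,4-bis(benzyloxy)phenyllithium 17 (not isolated)
Conditions: 16, n-BuLi (1.25 equiv), THF, −78 °C; then 15, −78 °C; AcOH quench at −78 °C
Reagents that add atoms: none
Why: Acyl substitution of an aryl lactone by an aryllithium stops at the ketone because the phenyl-ester-type carbonyl of 15 is far more electrophilic than the p-alkoxyaryl ketone released as its lithium phenoxide, and the cold acetic acid quench prevents a retro-Michael escape through an o-quinone methide that would scramble C4.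

Step 13
Reactants: 18 keto-phenol
Product: 19 (4S)-5,7-dibenzyloxy-2-(3,4-dibenzyloxyphenyl)-4-(pentadeca-O-benzyl trimer-8-yl)-4H-chromene (flav-2-ene)
Conditions: PPTS (10 mol %), 4 Å MS, toluene, argon, 60 °C
Reagents that add atoms: none
Why: Acid-catalysed cyclodehydration of a 3-(2-hydroxyaryl)propiophenone, a known entry to 2-aryl-4H-chromenes, proceeds by hemiketal formation, ionisation to the aryl-stabilised oxocarbenium ion and loss of H3, while the weak acid and the exclusion of air spare the interflavan bonds and prevent oxidation to the flavylium ion.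

Step 14
Reactants: 19 flav-2-ene
Product: 21 nonadeca-O-benzyl catechin tetramer with free 3-OH in the top unit (top unit 2R,3S,4S), via C3 alkylborane 20 (not isolated)
Conditions: BH3·THF (5 equiv), THF, 0 °C to rt; then aq NaOH, H2O2, 0 °C
Reagents that add atoms: hydrogen peroxide, OO
Why: Hydroboration–oxidation of a flav-2-ene, a known route to 2,3-trans-flavan-3-ols, places boron on C3 (β to O1 and the less substituted alkene carbon), adds H and B syn on the face anti to the pseudoaxial C4 aryl group, and oxidises with retention, so that C4 dictates 3S (3,4-trans) and 2R (2,3-trans) in one operation.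

Step 15
Reactants: 21 nonadeca-O-benzyl tetramer
Product: 22 catechin-(4α→8)-catechin-(4α→8)-catechin-(4α→8)-catechin (target)
Conditions: H2 (1 atm), Pd(OH)2/C, THF–MeOH–H2O, rt
Reagents that add atoms: none
Why: Catalytic hydrogenolysis cleaves all nineteen benzyl ethers under neutral conditions that are established for procyanidin oligomers and leave the interflavan bonds, the C2–O1 bonds and all eleven stereocentres intact.

Compound list

1 | (+)-catechin (2R,3S) | Oc1cc(O)c2c(c1)O[C@H](c1ccc(O)c(O)c1)[C@@H](O)C2 | starting material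
2 | 5,7,3',4'-tetra-O-benzyl-(+)-catechin | c1c(OCc3ccccc3)cc(OCc3ccccc3)c2c1O[C@H](c1ccc(OCc3ccccc3)c(OCc3ccccc3)c1)[C@@H](O)C2 | intermediate
3 | 3,5,7,3',4'-penta-O-benzyl-(+)-catechin | c1c(OCc3ccccc3)cc(OCc3ccccc3)c2c1O[C@H](c1ccc(OCc3ccccc3)c(OCc3ccccc3)c1)[C@@H](OCc3ccccc3)C2 | intermediate
4 | (2R,3S,4S)-penta-O-benzyl-4-(2-ethoxyethoxy)catechin | c1c(OCc3ccccc3)cc(OCc3ccccc3)c2c1O[C@H](c1ccc(OCc3ccccc3)c(OCc3ccccc3)c1)[C@@H](OCc3ccccc3)[C@H]2OCCOCC | intermediate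
5 | deca-O-benzyl catechin-(4α→8)-catechin | c1c(OCc3ccccc3)cc(OCc3ccccc3)c2c1O[C@H](c1ccc(OCc3ccccc3)c(OCc3ccccc3)c1)[C@@H](OCc3ccccc3)[C@@H]2c1c(OCc3ccccc3)cc(OCc3ccccc3)c2c1O[C@H](c1ccc(OCc3ccccc3)c(OCc3ccccc3)c1)[C@@H](OCc3ccccc3)C2 | intermediate
6 | (2R,3S,4S)-8-bromo-penta-O-benzyl-4-(2-ethoxyethoxy)catechin | Brc1c(OCc3ccccc3)cc(OCc3ccccc3)c2c1O[C@H](c1ccc(OCc3ccccc3)c(OCc3ccccc3)c1)[C@@H](OCc3ccccc3)[C@H]2OCCOCC | intermediate
7 | 8-bromo-pentadeca-O-benzyl catechin trimer (4α→8 links) | Brc1c(OCc3ccccc3)cc(OCc3ccccc3)c2c1O[C@H](c1ccc(OCc3ccccc3)c(OCc3ccccc3)c1)[C@@H](OCc3ccccc3)[C@@H]2c1c(OCc3ccccc3)cc(OCc3ccccc3)c2c1O[C@H](c1ccc(OCc3ccccc3)c(OCc3ccccc3)c1)[C@@H](OCc3ccccc3)[C@@H]2c1c(OCc3ccccc3)cc(OCc3ccccc3)c2c1O[C@H](c1ccc(OCc3ccccc3)c(OCc3ccccc3)c1)[C@@H](OCc3ccccc3)C2 | intermediate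
8 | 8-lithio-pentadeca-O-benzyl trimer | [Li]c1c(OCc3ccccc3)cc(OCc3ccccc3)c2c1O[C@H](c1ccc(OCc3ccccc3)c(OCc3ccccc3)c1)[C@@H](OCc3ccccc3)[C@@H]2c1c(OCc3ccccc3)cc(OCc3ccccc3)c2c1O[C@H](c1ccc(OCc3ccccc3)c(OCc3ccccc3)c1)[C@@H](OCc3ccccc3)[C@@H]2c1c(OCc3ccccc3)cc(OCc3ccccc3)c2c1O[C@H](c1ccc(OCc3ccccc3)c(OCc3ccccc3)c1)[C@@H](OCc3ccccc3)C2 | intermediate
9 | pentadeca-O-benzyl trimer 8-carbaldehyde | O=Cc1c(OCc3ccccc3)cc(OCc3ccccc3)c2c1O[C@H](c1ccc(OCc3ccccc3)c(OCc3ccccc3)c1)[C@@H](OCc3ccccc3)[C@@H]2c1c(OCc3ccccc3)cc(OCc3ccccc3)c2c1O[C@H](c1ccc(OCc3ccccc3)c(OCc3ccccc3)c1)[C@@H](OCc3ccccc3)[C@@H]2c1c(OCc3ccccc3)cc(OCc3ccccc3)c2c1O[C@H](c1ccc(OCc3ccccc3)c(OCc3ccccc3)c1)[C@@H](OCc3ccccc3)C2 | intermediate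
10 | 3',5'-dibenzyloxyacetophenone | CC(=O)c1cc(OCc2ccccc2)cc(OCc2ccccc2)c1 | starting material
11 | 2'-bromo-3',5'-dibenzyloxyacetophenone | CC(=O)c1cc(OCc2ccccc2)cc(OCc2ccccc2)c1Br | intermediate
12 | (E)-2'-bromochalcone carrying the trimer at Cβ | O=C(c4cc(OCc3ccccc3)cc(OCc3ccccc3)c4Br)/C=C/c1c(OCc3ccccc3)cc(OCc3ccccc3)c2c1O[C@H](c1ccc(OCc3ccccc3)c(OCc3ccccc3)c1)[C@@H](OCc3ccccc3)[C@@H]2c1c(OCc3ccccc3)cc(OCc3ccccc3)c2c1O[C@H](c1ccc(OCc3ccccc3)c(OCc3ccccc3)c1)[C@@H](OCc3ccccc3)[C@@H]2c1c(OCc3ccccc3)cc(OCc3ccccc3)c2c1O[C@H](c1ccc(OCc3ccccc3)c(OCc3ccccc3)c1)[C@@H](OCc3ccccc3)C2 | intermediate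
13 | (3S)-4,6-dibenzyloxy-3-(trimer-8-yl)indan-1-one | O=C4C[C@@H](c5c(OCc3ccccc3)cc(OCc3ccccc3)cc45)c1c(OCc3ccccc3)cc(OCc3ccccc3)c2c1O[C@H](c1ccc(OCc3ccccc3)c(OCc3ccccc3)c1)[C@@H](OCc3ccccc3)[C@@H]2c1c(OCc3ccccc3)cc(OCc3ccccc3)c2c1O[C@H](c1ccc(OCc3ccccc3)c(OCc3ccccc3)c1)[C@@H](OCc3ccccc3)[C@@H]2c1c(OCc3ccccc3)cc(OCc3ccccc3)c2c1O[C@H](c1ccc(OCc3ccccc3)c(OCc3ccccc3)c1)[C@@H](OCc3ccccc3)C2 | intermediate
14 | Criegee adduct: 1-hydroxy-1-(3-chlorobenzoylperoxy)indane (C1 undefined) | OC4(OOC(=O)c6cccc(Cl)c6)C[C@@H](c5c(OCc3ccccc3)cc(OCc3ccccc3)cc45)c1c(OCc3ccccc3)cc(OCc3ccccc3)c2c1O[C@H](c1ccc(OCc3ccccc3)c(OCc3ccccc3)c1)[C@@H](OCc3ccccc3)[C@@H]2c1c(OCc3ccccc3)cc(OCc3ccccc3)c2c1O[C@H](c1ccc(OCc3ccccc3)c(OCc3ccccc3)c1)[C@@H](OCc3ccccc3)[C@@H]2c1c(OCc3ccccc3)cc(OCc3ccccc3)c2c1O[C@H](c1ccc(OCc3ccccc3)c(OCc3ccccc3)c1)[C@@H](OCc3ccccc3)C2 | intermediate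
15 | (4S)-5,7-dibenzyloxy-4-(trimer-8-yl)-3,4-dihydrocoumarin | O=C4C[C@@H](c5c(OCc3ccccc3)cc(OCc3ccccc3)cc5O4)c1c(OCc3ccccc3)cc(OCc3ccccc3)c2c1O[C@H](c1ccc(OCc3ccccc3)c(OCc3ccccc3)c1)[C@@H](OCc3ccccc3)[C@@H]2c1c(OCc3ccccc3)cc(OCc3ccccc3)c2c1O[C@H](c1ccc(OCc3ccccc3)c(OCc3ccccc3)c1)[C@@H](OCc3ccccc3)[C@@H]2c1c(OCc3ccccc3)cc(OCc3ccccc3)c2c1O[C@H](c1ccc(OCc3ccccc3)c(OCc3ccccc3)c1)[C@@H](OCc3ccccc3)C2 | intermediate
16 | 4-bromo-1,2-bis(benzyloxy)benzene | Brc1ccc(OCc2ccccc2)c(OCc2ccccc2)c1 | starting material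
17 | 3,4-bis(benzyloxy)phenyllithium | [Li]c1ccc(OCc2ccccc2)c(OCc2ccccc2)c1 | intermediate
18 | (3S)-keto-phenol (ring-opened 2-aryl lactol) | O=C(c4ccc(OCc3ccccc3)c(OCc3ccccc3)c4)C[C@@H](c5c(OCc3ccccc3)cc(OCc3ccccc3)cc5O)c1c(OCc3ccccc3)cc(OCc3ccccc3)c2c1O[C@H](c1ccc(OCc3ccccc3)c(OCc3ccccc3)c1)[C@@H](OCc3ccccc3)[C@@H]2c1c(OCc3ccccc3)cc(OCc3ccccc3)c2c1O[C@H](c1ccc(OCc3ccccc3)c(OCc3ccccc3)c1)[C@@H](OCc3ccccc3)[C@@H]2c1c(OCc3ccccc3)cc(OCc3ccccc3)c2c1O[C@H](c1ccc(OCc3ccccc3)c(OCc3ccccc3)c1)[C@@H](OCc3ccccc3)C2 | intermediate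
19 | (4S)-2-aryl-4-(trimer-8-yl)-4H-chromene (flav-2-ene) | O(Cc3ccccc3)c6ccc(cc6OCc3ccccc3)C4=C[C@@H](c5c(OCc3ccccc3)cc(OCc3ccccc3)cc5O4)c1c(OCc3ccccc3)cc(OCc3ccccc3)c2c1O[C@H](c1ccc(OCc3ccccc3)c(OCc3ccccc3)c1)[C@@H](OCc3ccccc3)[C@@H]2c1c(OCc3ccccc3)cc(OCc3ccccc3)c2c1O[C@H](c1ccc(OCc3ccccc3)c(OCc3ccccc3)c1)[C@@H](OCc3ccccc3)[C@@H]2c1c(OCc3ccccc3)cc(OCc3ccccc3)c2c1O[C@H](c1ccc(OCc3ccccc3)c(OCc3ccccc3)c1)[C@@H](OCc3ccccc3)C2 | intermediate
20 | C3 alkylborane of the top unit (written as RBH2) | O(Cc3ccccc3)c1cc(OCc3ccccc3)c2c(c1)O[C@H](c1ccc(OCc3ccccc3)c(OCc3ccccc3)c1)[C@@H](B)[C@@H]2c1c(OCc3ccccc3)cc(OCc3ccccc3)c2c1O[C@H](c1ccc(OCc3ccccc3)c(OCc3ccccc3)c1)[C@@H](OCc3ccccc3)[C@@H]2c1c(OCc3ccccc3)cc(OCc3ccccc3)c2c1O[C@H](c1ccc(OCc3ccccc3)c(OCc3ccccc3)c1)[C@@H](OCc3ccccc3)[C@@H]2c1c(OCc3ccccc3)cc(OCc3ccccc3)c2c1O[C@H](c1ccc(OCc3ccccc3)c(OCc3ccccc3)c1)[C@@H](OCc3ccccc3)C2 | intermediate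
21 | nonadeca-O-benzyl catechin tetramer, top-unit 3-OH free | O(Cc3ccccc3)c1cc(OCc3ccccc3)c2c(c1)O[C@H](c1ccc(OCc3ccccc3)c(OCc3ccccc3)c1)[C@@H](O)[C@@H]2c1c(OCc3ccccc3)cc(OCc3ccccc3)c2c1O[C@H](c1ccc(OCc3ccccc3)c(OCc3ccccc3)c1)[C@@H](OCc3ccccc3)[C@@H]2c1c(OCc3ccccc3)cc(OCc3ccccc3)c2c1O[C@H](c1ccc(OCc3ccccc3)c(OCc3ccccc3)c1)[C@@H](OCc3ccccc3)[C@@H]2c1c(OCc3ccccc3)cc(OCc3ccccc3)c2c1O[C@H](c1ccc(OCc3ccccc3)c(OCc3ccccc3)c1)[C@@H](OCc3ccccc3)C2 | intermediate
22 | catechin-(4α→8)-catechin-(4α→8)-catechin-(4α→8)-catechin, CNP0236700.2 | Oc1cc(O)c2c(c1)O[C@H](c1ccc(O)c(O)c1)[C@@H](O)[C@@H]2c1c(O)cc(O)c2c1O[C@H](c1ccc(O)c(O)c1)[C@@H](O)[C@@H]2c1c(O)cc(O)c2c1O[C@H](c1ccc(O)c(O)c1)[C@@H](O)[C@@H]2c1c(O)cc(O)c2c1O[C@H](c1ccc(O)c(O)c1)[C@@H](O)C2 | target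

Total step count: 15. Longest linear sequence: 13 steps (1 → 2 → 3 → 4 → 5 → 7 → 9 → 12 → 13 → 15 → 18 → 19 → 21 → 22, that is steps 1–4, 6, 7 and 9–15). Steps 5 and 8 are side branches.

Steps most likely to fail

Step 11. Peracid addition to the conjugated aryl ketone may be slow. Ring hydroxylation of the benzyloxy arenes, acid cleavage of an interflavan bond or competing migration of the CH2 group could then overtake the wanted aryl shift. In the fallback the top unit is brought in as an intact catechin electrophile instead of being built by ring expansion.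
- It sets out from 7. Bromine–lithium exchange (n-BuLi, THF, −78 °C) and a methanol quench give pentadeca-O-benzyl catechin trimer F1.
- Me3SiOTf-catalysed Friedel–Crafts coupling of F1 with 6, as in step 6, gives 8-bromo-eicosa-O-benzyl catechin tetramer F2.
- Hydrogenolysis (H2, Pd(OH)2/C, Et3N, THF–MeOH–H2O) removes the bromine and all benzyl groups, and the route is rejoined at 22.

Step 10. The aryl–palladium species and Cβ are both flanked by two ortho substituents. Hydrodebromination or conjugate reduction of the enone may therefore outrun insertion, and a mismatched pairing of ligand and homochiral trimer may erode facial selectivity. The fallback closes the same C3–C3a bond from boron under rhodium catalysis.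
- It sets out from 12. Miyaura borylation (Pd(dppf)Cl2, B2pin2, KOAc, dioxane, 80 °C) gives the 2'-pinacolboronate chalcone F3.
- A redox-neutral asymmetric intramolecular 1,4-addition ([Rh(C2H4)2Cl]2, MonoPhos, aq K3PO4, toluene), known for such boronate chalcones, closes the ring and rejoins the route at 13.

Step 14. The C3 borane lies antiperiplanar to the C2–O1 bond and may ring-open by β-elimination of the aryloxide. The facial bias exerted by the C4 aryl group may also prove insufficient. The fallback oxygenates C3 at the lactone stage and sets C2 by ionic reduction.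
- It sets out from 15. Enolate hydroxylation anti to the C4 aryl group (KN(SiMe3)2, 2-(phenylsulfonyl)-3-phenyloxaziridine, THF, −78 °C) gives (3S,4S)-3-hydroxy lactone F4.
- Benzyl 2,2,2-trichloroacetimidate with catalytic TfOH gives (3S,4S)-3-benzyloxy lactone F5.
- Addition of 17 at −78 °C gives 2-aryl lactol F6.
- Et3SiH and BF3·OEt2 (CH2Cl2, −78 to −40 °C) deliver hydride axially to the oxocarbenium ion and give the 2,3-trans eicosa-O-benzyl catechin tetramer F7.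
- Hydrogenolysis as in step 15 rejoins the route at 22.

Further compounds

F1 | step 11 | pentadeca-O-benzyl catechin trimer | c1c(OCc3ccccc3)cc(OCc3ccccc3)c2c1O[C@H](c1ccc(OCc3ccccc3)c(OCc3ccccc3)c1)[C@@H](OCc3ccccc3)[C@@H]2c1c(OCc3ccccc3)cc(OCc3ccccc3)c2c1O[C@H](c1ccc(OCc3ccccc3)c(OCc3ccccc3)c1)[C@@H](OCc3ccccc3)[C@@H]2c1c(OCc3ccccc3)cc(OCc3ccccc3)c2c1O[C@H](c1ccc(OCc3ccccc3)c(OCc3ccccc3)c1)[C@@H](OCc3ccccc3)C2
F2 | step 11 | 8-bromo-eicosa-O-benzyl catechin tetramer | Brc1c(OCc3ccccc3)cc(OCc3ccccc3)c2c1O[C@H](c1ccc(OCc3ccccc3)c(OCc3ccccc3)c1)[C@@H](OCc3ccccc3)[C@@H]2c1c(OCc3ccccc3)cc(OCc3ccccc3)c2c1O[C@H](c1ccc(OCc3ccccc3)c(OCc3ccccc3)c1)[C@@H](OCc3ccccc3)[C@@H]2c1c(OCc3ccccc3)cc(OCc3ccccc3)c2c1O[C@H](c1ccc(OCc3ccccc3)c(OCc3ccccc3)c1)[C@@H](OCc3ccccc3)[C@@H]2c1c(OCc3ccccc3)cc(OCc3ccccc3)c2c1O[C@H](c1ccc(OCc3ccccc3)c(OCc3ccccc3)c1)[C@@H](OCc3ccccc3)C2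
F3 | step 10 | 2'-pinacolboronate chalcone | O=C(c4cc(OCc3ccccc3)cc(OCc3ccccc3)c4B5OC(C)(C)C(C)(C)O5)/C=C/c1c(OCc3ccccc3)cc(OCc3ccccc3)c2c1O[C@H](c1ccc(OCc3ccccc3)c(OCc3ccccc3)c1)[C@@H](OCc3ccccc3)[C@@H]2c1c(OCc3ccccc3)cc(OCc3ccccc3)c2c1O[C@H](c1ccc(OCc3ccccc3)c(OCc3ccccc3)c1)[C@@H](OCc3ccccc3)[C@@H]2c1c(OCc3ccccc3)cc(OCc3ccccc3)c2c1O[C@H](c1ccc(OCc3ccccc3)c(OCc3ccccc3)c1)[C@@H](OCc3ccccc3)C2
F4 | step 14 | (3S,4S)-3-hydroxy lactone | O=C4[C@@H](O)[C@@H](c5c(OCc3ccccc3)cc(OCc3ccccc3)cc5O4)c1c(OCc3ccccc3)cc(OCc3ccccc3)c2c1O[C@H](c1ccc(OCc3ccccc3)c(OCc3ccccc3)c1)[C@@H](OCc3ccccc3)[C@@H]2c1c(OCc3ccccc3)cc(OCc3ccccc3)c2c1O[C@H](c1ccc(OCc3ccccc3)c(OCc3ccccc3)c1)[C@@H](OCc3ccccc3)[C@@H]2c1c(OCc3ccccc3)cc(OCc3ccccc3)c2c1O[C@H](c1ccc(OCc3ccccc3)c(OCc3ccccc3)c1)[C@@H](OCc3ccccc3)C2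
F5 | step 14 | (3S,4S)-3-benzyloxy lactone | O=C4[C@@H](OCc3ccccc3)[C@@H](c5c(OCc3ccccc3)cc(OCc3ccccc3)cc5O4)c1c(OCc3ccccc3)cc(OCc3ccccc3)c2c1O[C@H](c1ccc(OCc3ccccc3)c(OCc3ccccc3)c1)[C@@H](OCc3ccccc3)[C@@H]2c1c(OCc3ccccc3)cc(OCc3ccccc3)c2c1O[C@H](c1ccc(OCc3ccccc3)c(OCc3ccccc3)c1)[C@@H](OCc3ccccc3)[C@@H]2c1c(OCc3ccccc3)cc(OCc3ccccc3)c2c1O[C@H](c1ccc(OCc3ccccc3)c(OCc3ccccc3)c1)[C@@H](OCc3ccccc3)C2
F6 | step 14 | 2-aryl lactol (C2 undefined) | OC4(c6ccc(OCc3ccccc3)c(OCc3ccccc3)c6)[C@@H](OCc3ccccc3)[C@@H](c5c(OCc3ccccc3)cc(OCc3ccccc3)cc5O4)c1c(OCc3ccccc3)cc(OCc3ccccc3)c2c1O[C@H](c1ccc(OCc3ccccc3)c(OCc3ccccc3)c1)[C@@H](OCc3ccccc3)[C@@H]2c1c(OCc3ccccc3)cc(OCc3ccccc3)c2c1O[C@H](c1ccc(OCc3ccccc3)c(OCc3ccccc3)c1)[C@@H](OCc3ccccc3)[C@@H]2c1c(OCc3ccccc3)cc(OCc3ccccc3)c2c1O[C@H](c1ccc(OCc3ccccc3)c(OCc3ccccc3)c1)[C@@H](OCc3ccccc3)C2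
F7 | step 14 | eicosa-O-benzyl catechin tetramer | c1c(OCc3ccccc3)cc(OCc3ccccc3)c2c1O[C@H](c1ccc(OCc3ccccc3)c(OCc3ccccc3)c1)[C@@H](OCc3ccccc3)[C@@H]2c1c(OCc3ccccc3)cc(OCc3ccccc3)c2c1O[C@H](c1ccc(OCc3ccccc3)c(OCc3ccccc3)c1)[C@@H](OCc3ccccc3)[C@@H]2c1c(OCc3ccccc3)cc(OCc3ccccc3)c2c1O[C@H](c1ccc(OCc3ccccc3)c(OCc3ccccc3)c1)[C@@H](OCc3ccccc3)[C@@H]2c1c(OCc3ccccc3)cc(OCc3ccccc3)c2c1O[C@H](c1ccc(OCc3ccccc3)c(OCc3ccccc3)c1)[C@@H](OCc3ccccc3)C2
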